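**Assumption:** the SMILES is taken literally (C2=C3 is Z, acyl carbon cis to C4; the 3-acyltetronic acid is drawn as its exocyclic enol). Locants used below: C1 = acyl carbon, C2–C9 = chain, C10–C15 = cyclohexene (C12 bears CO2H, C15 is the spiro carbon), tetronate atoms keep furanone numbering. The target is (2Z,4R,6R,10S,13S,15S); compounds 1, 2, 6, 12, 15 and 20 are purchased.

## Retrosynthetic overview

1. The target ⇐ tert-butyl ester 28 ⇐ light-driven 1,3-acyl shift (O→C) of the isomeric 13-membered enol-ester macrolactone 27; this forms the C1–tetronate C3 bond and the carbocycle.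
2. 27 ⇐ intramolecular Diels–Alder reaction of the O-acyl 5-methylidenetetronate 26; this forms the cyclohexene, the spiro centre and the macrolactone at once and sets C10, C13 and C15.
3. 26 ⇐ trienoic acid 19 + 4-methoxy-5-methylidenefuranone 23 (from methyl tetronate 20; the tetronate ring is bought).
4. 19 ⇐ Suzuki–Miyaura coupling of alkynoic acid 14 with iodo-enoate 17; 14 ⇐ Still–Gennari olefination of aldehyde 11.
5. 11 ⇐ invertive Cu-catalysed sp3–sp3 coupling of the Roche-type Grignard 8 (C4) with the propylene-oxide-derived tosylate 5 (C6).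

## Route

Step 1
Reactants: 1 4-bromo-1-(trimethylsilyl)but-1-yne; 2 (S)-propylene oxide
Product: 4 (2S)-7-(trimethylsilyl)hept-6-yn-2-ol, via alkylmagnesium bromide 3 (not isolated)
Conditions: Mg, THF, rt; then 2, CuI (10 mol%), −30 → 0 °C; aq. NH4Cl
Reagents that add atoms: none
Why: Cu-catalysed Grignard opening of a terminal epoxide occurs by SN2 attack at the CH2 terminus, so the bought S carbinol centre (future C6) is not touched.

Step 2
Reactants: 4 (2S)-7-(trimethylsilyl)hept-6-yn-2-ol
Product: 5 (2S)-7-(trimethylsilyl)hept-6-yn-2-yl 4-methylbenzenesulfonate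
Conditions: TsCl, Et3N, DMAP (cat.), CH2Cl2, 0 °C → rt
Reagents that add atoms: 4-toluenesulfonyl chloride, Cc1ccc(cc1)S(=O)(=O)Cl
Why: O-sulfonylation of a secondary alcohol forms only the O–S bond, so configuration is retained.

Step 3
Reactants: 6 (2S)-3-bromo-2-methylpropan-1-ol
Product: 7 [(2S)-3-bromo-2-methylpropoxy](tert-butyl)dimethylsilane
Conditions: TBSCl, imidazole, CH2Cl2, 0 °C → rt
Reagents that add atoms: tert-butyldimethylsilyl chloride, CC(C)(C)[Si](C)(C)Cl
Why: Standard silyl protection of the primary alcohol so that the bromide can be turned into a Grignard reagent; the stereocentre (future C4) is not involved.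

Step 4
Reactants: 7 [(2S)-3-bromo-2-methylpropoxy](tert-butyl)dimethylsilane; 5 (2S)-7-(trimethylsilyl)hept-6-yn-2-yl 4-methylbenzenesulfonate
Product: 9 tert-butyl{[(2R,4R)-2,4-dimethyl-9-(trimethylsilyl)non-8-yn-1-yl]oxy}dimethylsilane, via alkylmagnesium bromide 8 (not isolated)
Conditions: 7, Mg, THF, rt; then 5, CuI (10 mol%), TMEDA (20 mol%), LiOMe (1 equiv), THF, 0 °C, 24 h
Reagents that add atoms: none
Why: Cu-catalysed sp3–sp3 cross-coupling of a secondary alkyl tosylate with a primary alkyl Grignard reagent proceeds by SN2 displacement with inversion, so the S tosylate gives the R configuration at C6 and, with the untouched Roche-derived C4, the syn-1,3-dimethyl array.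

Step 5
Reactants: 9 tert-butyl{[(2R,4R)-2,4-dimethyl-9-(trimethylsilyl)non-8-yn-1-yl]oxy}dimethylsilane
Product: 10 (2R,4R)-2,4-dimethylnon-8-yn-1-ol
Conditions: Bu4NF (2.5 equiv), THF, 0 °C → rt
Reagents that add atoms: none
Why: Fluoride cleaves both the O–Si and the alkynyl C–Si bond in one operation (global desilylation).

Step 6
Reactants: 10 (2R,4R)-2,4-dimethylnon-8-yn-1-ol
Product: 11 (2R,4R)-2,4-dimethylnon-8-ynal
Conditions: Dess–Martin periodinane, CH2Cl2, 0 °C → rt; used at once
Reagents that add atoms: none
Why: Dess–Martin oxidation is near-neutral and does not epimerise the α-methyl aldehyde or touch the terminal alkyne.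

Step 7
Reactants: 11 (2R,4R)-2,4-dimethylnon-8-ynal; 12 ethyl 2-[bis(2,2,2-trifluoroethoxy)phosphoryl]propanoate
Product: 13 ethyl (2Z,4R,6R)-2,4,6-trimethylundec-2-en-10-ynoate
Conditions: 12, KN(SiMe3)2, 18-crown-6, THF, −78 °C; then 11, −78 °C
Reagents that add atoms: none
Why: Still–Gennari olefination with the electron-poor phosphonate and a dissociated potassium counter-ion eliminates under kinetic control to the Z trisubstituted enoate (ester cis to C4), at a temperature where the α-stereocentre does not epimerise.

Step 8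
Reactants: 13 ethyl (2Z,4R,6R)-2,4,6-trimethylundec-2-en-10-ynoate
Product: 14 (2Z,4R,6R)-2,4,6-trimethylundec-2-en-10-ynoic acid
Conditions: LiOH, THF/MeOH/H2O, 45 °C; then 1 M HCl
Reagents that add atoms: lithium hydroxide, [Li+].[OH-]
Why: Saponification at this stage, before any other ester is present, avoids a later selective hydrolysis and leaves the Z geometry and the alkyne intact.

Step 9
Reactants: 15 tert-butyl but-2-ynoate
Product: 17 tert-butyl (2E)-2-iodobut-2-enoate, via vinylstannane 16 (not isolated)
Conditions: Bu3SnH, Pd(PPh3)4 (2 mol%), THF, 0 °C → rt; then I2, CH2Cl2, 0 °C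
Reagents that add atoms: iodine, II
Why: Pd-catalysed hydrostannation of an ynoate is a syn addition that places tin on the α-carbon, so the methyl ends up cis to the ester, and iododestannylation then occurs with retention.

Step 10
Reactants: 14 (2Z,4R,6R)-2,4,6-trimethylundec-2-en-10-ynoic acid; 17 tert-butyl (2E)-2-iodobut-2-enoate
Product: 19 (2Z,4R,6R,10E,12Z)-12-(tert-butoxycarbonyl)-2,4,6-trimethyltetradeca-2,10,12-trienoic acid, via alkenylborane 18 (not isolated)
Conditions: Cy2BH (2.2 equiv), THF, 0 °C → rt; then 17, Pd(PPh3)4 (5 mol%), 2 M aq. NaOH, THF, 40 °C; then 1 M HCl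
Reagents that add atoms: none
Why: The first equivalent of borane masks the acid as its borinate, the second adds syn and anti-Markovnikov to the alkyne to give the E alkenylborane, and Suzuki–Miyaura coupling with retention at both partners gives the diene with the 10E alkene and the ethylidene methyl cis to the ester.

Step 11
Reactants: 20 4-methoxyfuran-2(5H)-one
Product: 23 4-methoxy-5-methylidenefuran-2(5H)-one, via Mannich base 21 (not isolated), via trimethylammonium iodide 22 (not isolated)
Conditions: LiN(iPr)2, THF, −78 °C; CH2=NMe2+ I−, −78 → 0 °C; then MeI, MeOH, rt; then aq. NaHCO3, CH2Cl2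
Reagents that add atoms: N,N-dimethylmethyleneiminium iodide, C=[N+](C)C.[I-]
Why: γ-Deprotonation of methyl tetronate at C5, Mannich reaction, quaternisation and E1cB elimination is the standard α-methylenation sequence for lactones and gives the exocyclic alkene.

Step 12
Reactants: 19 (2Z,4R,6R,10E,12Z)-12-(tert-butoxycarbonyl)-2,4,6-trimethyltetradeca-2,10,12-trienoic acid; 23 4-methoxy-5-methylidenefuran-2(5H)-one
Product: 26 2-methylidene-5-oxo-2,5-dihydrofuran-3-yl (2Z,4R,6R,10E,12Z)-12-(tert-butoxycarbonyl)-2,4,6-trimethyltetradeca-2,10,12-trienoate, via acid chloride 24 (not isolated), via lithium tetronate 25 (not isolated)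
Conditions: 23, LiCl (1.2 equiv), DMF, 50 °C; separately 19, 1-chloro-N,N,2-trimethylprop-1-en-1-amine, CH2Cl2, 0 °C; combine at −20 → 0 °C
Reagents that add atoms: none
Why: Chloride demethylates the vinylogous carbonate by SN2 at the methyl group, and the tetronate anion is then acylated on oxygen (kinetic site, no nucleophilic catalyst) by an acid chloride made under neutral conditions so that the Z enoyl group does not isomerise.

Step 13
Reactants: 26 2-methylidene-5-oxo-2,5-dihydrofuran-3-yl (2Z,4R,6R,10E,12Z)-12-(tert-butoxycarbonyl)-2,4,6-trimethyltetradeca-2,10,12-trienoate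
Product: 27 spiro enol-ester macrolactone (Diels–Alder adduct; tert-butyl ester; 2Z; 4R,6R,10S,13S,15S)
Conditions: PhMe (0.5 mM), BHT (0.1 equiv), 100 °C, dark, 24 h
Reagents that add atoms: none
Why: Thermal intramolecular Diels–Alder reaction of the exocyclic alkene of the 4-acyloxy-5-methylidenefuranone with the 1,4-dialkyl-2-alkoxycarbonyl diene: the tether enforces C10–C15 and C13–C14 bonding; the 10E alkene and the outward ethylidene methyl give H-10 and H-13 cis; the tether holds tetronate C4 endo (cis to C9); and the face is expected to be chosen by the bought C4/C6 centres, since allylic 1,3-strain across the Z enoate fixes C4–H in the enoate plane and the syn-1,3-dimethyl unit has one fold free of syn-pentane contacts, so that C10, C13 and C15 are set together.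

Step 14
Reactants: 27 spiro enol-ester macrolactone (Diels–Alder adduct; tert-butyl ester; 2Z; 4R,6R,10S,13S,15S)
Product: 28 tert-butyl ester of the target
Conditions: hν (254 nm, quartz flow cell), degassed MeCN (1 mM), −20 °C, to about 80% conversion
Reagents that add atoms: none
Why: Proposed new method: excitation of the 4-acyloxybutenolide (a vinylogous mixed anhydride) should cleave the enol O–acyl bond homolytically to a tetronyl/enoyl radical pair whose halves remain tied together in the 13-membered ring, so they cannot diffuse apart and recombine at the adjacent tetronate C3 (a least-motion 1,3-shift that involves no stereocentre), after which tautomerisation gives the chelated 3-acyl enol, which sheds light energy by excited-state proton transfer and therefore survives; the closest known reactions are the photo-Fries rearrangement of aryl esters and the photochemical O-to-C acyl shift of enol esters of cyclic 1,3-diketones, neither shown on tetronate O-esters nor as a macrolactone-to-carbocycle transposition.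

Step 15
Reactants: 28 tert-butyl ester of the target
Product: 29 target
Conditions: TFA/CH2Cl2 (1:4), 0 °C → rt, 1 h
Reagents that add atoms: none
Why: Acidolysis of the tert-butyl ester (loss of isobutene) frees the C12 acid without base, to which the acyltetronic acid and the Z enone would be more sensitive.

## Compound list

1 | 4-bromo-1-(trimethylsilyl)but-1-yne | C[Si](C)(C)C#CCCBr | starting material
2 | (S)-propylene oxide | C[C@H]1CO1 | starting material
3 | [4-(trimethylsilyl)but-3-yn-1-yl]magnesium bromide | C[Si](C)(C)C#CCC[Mg]Br | intermediate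
4 | (2S)-7-(trimethylsilyl)hept-6-yn-2-ol | C[C@H](O)CCCC#C[Si](C)(C)C | intermediate
5 | (2S)-7-(trimethylsilyl)hept-6-yn-2-yl 4-methylbenzenesulfonate | C[C@H](OS(=O)(=O)c1ccc(C)cc1)CCCC#C[Si](C)(C)C | intermediate
6 | (2S)-3-bromo-2-methylpropan-1-ol | OC[C@H](C)CBr | starting material
7 | [(2S)-3-bromo-2-methylpropoxy](tert-butyl)dimethylsilane | CC(C)(C)[Si](C)(C)OC[C@H](C)CBr | intermediate
8 | [(2S)-3-(tert-butyldimethylsilyloxy)-2-methylpropyl]magnesium bromide | CC(C)(C)[Si](C)(C)OC[C@H](C)C[Mg]Br | intermediate
9 | tert-butyl{[(2R,4R)-2,4-dimethyl-9-(trimethylsilyl)non-8-yn-1-yl]oxy}dimethylsilane | CC(C)(C)[Si](C)(C)OC[C@H](C)C[C@H](C)CCCC#C[Si](C)(C)C | intermediate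
10 | (2R,4R)-2,4-dimethylnon-8-yn-1-ol | OC[C@H](C)C[C@H](C)CCCC#C | intermediate
11 | (2R,4R)-2,4-dimethylnon-8-ynal | O=C[C@H](C)C[C@H](C)CCCC#C | intermediate
12 | ethyl 2-[bis(2,2,2-trifluoroethoxy)phosphoryl]propanoate | CCOC(=O)C(C)P(=O)(OCC(F)(F)F)OCC(F)(F)F | starting material
13 | ethyl (2Z,4R,6R)-2,4,6-trimethylundec-2-en-10-ynoate | CCOC(=O)/C(C)=C\[C@H](C)C[C@H](C)CCCC#C | intermediate
14 | (2Z,4R,6R)-2,4,6-trimethylundec-2-en-10-ynoic acid | OC(=O)/C(C)=C\[C@H](C)C[C@H](C)CCCC#C | intermediate
15 | tert-butyl but-2-ynoate | CC#CC(=O)OC(C)(C)C | starting material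
16 | tert-butyl (2E)-2-(tributylstannyl)but-2-enoate (methyl cis to ester) | C/C=C(/[Sn](CCCC)(CCCC)CCCC)C(=O)OC(C)(C)C | intermediate
17 | tert-butyl (2E)-2-iodobut-2-enoate (methyl cis to ester) | C/C=C(/I)C(=O)OC(C)(C)C | intermediate
18 | dicyclohexylboryl (2Z,4R,6R,10E)-11-(dicyclohexylboryl)-2,4,6-trimethylundeca-2,10-dienoate | O=C(OB(C1CCCCC1)C1CCCCC1)/C(C)=C\[C@H](C)C[C@H](C)CCC/C=C/B(C1CCCCC1)C1CCCCC1 | intermediate
19 | (2Z,4R,6R,10E,12Z)-12-(tert-butoxycarbonyl)-2,4,6-trimethyltetradeca-2,10,12-trienoic acid | OC(=O)/C(C)=C\[C@H](C)C[C@H](C)CCC/C=C/C(C(=O)OC(C)(C)C)=C/C | intermediate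
20 | 4-methoxyfuran-2(5H)-one (methyl tetronate) | COC1=CC(=O)OC1 | starting material
21 | 5-[(dimethylamino)methyl]-4-methoxyfuran-2(5H)-one (racemic) | COC1=CC(=O)OC1CN(C)C | intermediate
22 | [(3-methoxy-5-oxo-2,5-dihydrofuran-2-yl)methyl]trimethylammonium iodide (racemic) | COC1=CC(=O)OC1C[N+](C)(C)C.[I-] | intermediate
23 | 4-methoxy-5-methylidenefuran-2(5H)-one | COC1=CC(=O)OC1=C | intermediate
24 | (2Z,4R,6R,10E,12Z)-12-(tert-butoxycarbonyl)-2,4,6-trimethyltetradeca-2,10,12-trienoyl chloride | ClC(=O)/C(C)=C\[C@H](C)C[C@H](C)CCC/C=C/C(C(=O)OC(C)(C)C)=C/C | intermediate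
25 | lithium 2-methylidene-5-oxo-2,5-dihydrofuran-3-olate | [Li+].[O-]C1=CC(=O)OC1=C | intermediate
26 | 2-methylidene-5-oxo-2,5-dihydrofuran-3-yl ester of acid 19 (4-O-acyl 5-methylidenetetronate) | C=C1OC(=O)C=C1OC(=O)/C(C)=C\[C@H](C)C[C@H](C)CCC/C=C/C(C(=O)OC(C)(C)C)=C/C | intermediate
27 | Diels–Alder adduct: cyclohexene C10–C15 spiro-fused at C15 to a 4-acyloxyfuran-2(5H)-one, the (2Z)-enoyl chain closing a 13-membered lactone through the tetronate 4-oxygen; tert-butyl ester; 4R,6R,10S,13S,15S | CC1=C/[C@H](C)C[C@H](C)CCC[C@H]2C=C(C(=O)OC(C)(C)C)[C@@H](C)C[C@]23OC(=O)C=C3OC\1=O | intermediate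
28 | tert-butyl ester of the target | CC1=C/[C@H](C)C[C@H](C)CCC[C@H]2C=C(C(=O)OC(C)(C)C)[C@@H](C)C[C@]23OC(=O)\C(=C\1O)C3=O | intermediate
29 | target | CC1=C/[C@H](C)C[C@H](C)CCC[C@H]2C=C(C(=O)O)[C@@H](C)C[C@]23OC(=O)\C(=C\1O)C3=O | target

## Step count and risks

Total steps: 15. Longest linear sequence: 12 (steps 1, 2, 4, 5, 6, 7, 8, 10, 12, 13, 14, 15).

**Step 14 (the proposed new light-driven acyl shift).** The Z enoyl group is itself a chromophore with a γ-hydrogen cis to the carbonyl, so Z/E isomerisation or photoenolisation (which would erode C4) can compete, as can [2+2] addition of the butenolide. Low temperature, a neutral aprotic solvent, short residence time and partial conversion are meant to limit this; a triplet quencher such as piperylene can be added.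
Fallback, known chemistry: it sets out from 27 and comes back at 28. Compound 27 is treated with DMAP (1.5 equiv) and Et3N in CH2Cl2 at room temperature. This is the ground-state, nucleophile-mediated 4-O-acyl to 3-acyl rearrangement of tetronates: the macrolactone is opened to the N-acylpyridinium tetronate zwitterion F1, and the tetronate carbon then attacks the acylpyridinium to close the carbocycle as 28. DMAP is returned unchanged.

**Step 13 (macrocyclising Diels–Alder).** Endo/exo and facial selectivity rest on tether and remote-stereocentre control that is argued, not demonstrated; the adduct must be checked by NOE (H-10/H-13 cis; C9 cis to tetronate C4).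
Fallback: it sets out from 26 and comes back at 28. The acyl group is moved to carbon first: 26 with DMAP and Et3N in CH2Cl2 (0 °C → rt) gives the 3-acyl-5-methylidenetetronic acid F2. F2 is then heated in PhMe (80–100 °C, 0.5 mM). The planar, chelated 3-acyltetronic acid is a stronger dienophile with a different tether geometry, the one used in known intramolecular Diels–Alder routes to spirotetronates, and the cycloaddition gives 28 directly, bypassing 27 and step 14.

**Step 12 (demethylation and O-acylation of the methylidene tetronate).** The anion 25 and the product 26 are polymerisable Michael acceptors, and C-acylation or chloride addition may interfere.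
Fallback: it sets out from 23 (with 19) and comes back at 26; the exocyclic alkene is masked while the ester is made. PhSeSePh/NaBH4 in EtOH (0 °C) adds benzeneselenol to 23 to give 4-methoxy-5-[(phenylselanyl)methyl]furan-2(5H)-one F3. LiCl in DMF (60 °C) followed by acid gives the stable 4-hydroxy-5-[(phenylselanyl)methyl]furan-2(5H)-one F4. DCC coupling with 19 (CH2Cl2, 0 °C, no DMAP) gives the 4-O-acyl tetronate F5 as a mixture of epimers at the selenide-bearing carbon, which does not matter. H2O2 in THF (0 °C) oxidises it to the selenoxide F6, which undergoes syn-elimination at room temperature to give 26.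

## Further compounds

F1 | step 14 | N-acyl-4-(dimethylamino)pyridinium tetronate zwitterion from ring-opening of 27 | CN(C)c1cc[n+](cc1)C(=O)/C(C)=C\[C@H](C)C[C@H](C)CCC[C@H]2C=C(C(=O)OC(C)(C)C)[C@@H](C)C[C@]23OC(=O)C=C3[O-]
F2 | step 13 | 3-acyl-4-hydroxy-5-methylidenefuran-2(5H)-one (C-acyl isomer of 26; tert-butyl ester) | C=C1OC(=O)C(C(=O)/C(C)=C\[C@H](C)C[C@H](C)CCC/C=C/C(C(=O)OC(C)(C)C)=C/C)=C1O
F3 | step 12 | 4-methoxy-5-[(phenylselanyl)methyl]furan-2(5H)-one (racemic) | COC1=CC(=O)OC1C[Se]c1ccccc1
F4 | step 12 | 4-hydroxy-5-[(phenylselanyl)methyl]furan-2(5H)-one (racemic) | OC1=CC(=O)OC1C[Se]c1ccccc1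
F5 | step 12 | 5-oxo-2-[(phenylselanyl)methyl]-2,5-dihydrofuran-3-yl ester of acid 19 | O=C1C=C(OC(=O)/C(C)=C\[C@H](C)C[C@H](C)CCC/C=C/C(C(=O)OC(C)(C)C)=C/C)C(C[Se]c2ccccc2)O1
F6 | step 12 | selenoxide of F5 | O=C1C=C(OC(=O)/C(C)=C\[C@H](C)C[C@H](C)CCC/C=C/C(C(=O)OC(C)(C)C)=C/C)C(C[Se](=O)c2ccccc2)O1
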